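**Strategy.** Ring A of the flavone carries its two links to the pyranone, C8a–O1 and C4a–C4, on neighbouring carbons, with the C5 methoxy next to C4a. Both bonds are therefore made at once by inserting a ring A aryne (C4a≡C8a, C8 still hydrogen) into the carboxyl C–O bond of a ring B arylpropiolic acid: oxygen lands on C8a, the acyl carbon on C4a, and an o-hydroxyaryl ynone results. The aryne is released by fluoride from an o-silylaryl triflate made from syringaldehyde; the acid comes from 2-hydroxy-6-methoxybenzaldehyde. Amine-mediated 6-endo closure, C8 bromination–methoxylation and hydrogenolysis of two benzyl ethers complete the route.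

Key step: step 8

Remark: flavone locants (O1, C2, C3, C4, C4a, C5 to C8, C8a; ring B primed) are used for the corresponding atoms of all intermediates, also before the pyranone exists.

Step 1
Reactants: 1 syringaldehyde
Product: 2 4-(benzyloxy)-3,5-dimethoxybenzaldehyde
Conditions: BnBr, K2CO3, DMF, 60 °C
Reagents that add atoms: benzyl bromide, BrCc1ccccc1
Why: Williamson etherification of the phenoxide; the benzyl ether is chosen because it should survive the later organolithium, fluoride, amine and copper steps and leave by hydrogenolysis at the end.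

Step 2
Reactants: 2 4-(benzyloxy)-3,5-dimethoxybenzaldehyde
Product: 4 4-(benzyloxy)-3,5-dimethoxyphenol, via aryl formate 3 (not isolated)
Conditions: mCPBA, CH2Cl2, 0 °C to rt; then Et3N, MeOH, rt
Reagents that add atoms: 3-chloroperoxybenzoic acid, O=C(OO)c1cccc(Cl)c1
Why: Baeyer–Villiger (Dakin-type) oxidation in which the electron-rich trialkoxyaryl group migrates to give the aryl formate, which mild methanolysis cleaves to the phenol without touching the benzyl ether.

Step 3
Reactants: 4 4-(benzyloxy)-3,5-dimethoxyphenol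
Product: 5 4-(benzyloxy)-2-bromo-3,5-dimethoxyphenol
Conditions: NBS (1.0 equiv), CH2Cl2, −78 °C to 0 °C
Reagents that add atoms: N-bromosuccinimide, O=C1CCC(=O)N1Br
Why: Electrophilic aromatic bromination directed by the free hydroxyl; the para position is blocked and the two ortho positions are equivalent, so one equivalent at low temperature should give a single monobromide.

Step 4
Reactants: 5 4-(benzyloxy)-2-bromo-3,5-dimethoxyphenol
Product: 8 4-(benzyloxy)-3,5-dimethoxy-2-(trimethylsilyl)phenyl trifluoromethanesulfonate, via aryl trimethylsilyl ether 6 (not isolated), via lithium 2-silylphenoxide 7 (not isolated)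
Conditions: HMDS, THF, reflux, then evaporation; n-BuLi, THF, −100 °C; Tf2O, −100 °C to rt
Reagents that add atoms: hexamethyldisilazane, C[Si](C)(C)N[Si](C)(C)C; trifluoromethanesulfonic anhydride, O=S(=O)(OS(=O)(=O)C(F)(F)F)C(F)(F)F
Why: O-silylation, then bromine–lithium exchange triggers the 1,3 oxygen-to-carbon silyl shift (retro-Brook rearrangement) and the resulting phenoxide is triflated in the same flask, the standard one-pot route to o-silylaryl triflates; the exchange at −100 °C is faster than benzylic deprotonation.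

Step 5
Reactants: 9 2-hydroxy-6-methoxybenzaldehyde
Product: 10 2-(benzyloxy)-6-methoxybenzaldehyde
Conditions: BnBr, K2CO3, DMF, 60 °C
Reagents that add atoms: benzyl bromide, BrCc1ccccc1
Why: Williamson etherification; the same protecting group as on ring A allows one final deprotection.

Step 6
Reactants: 10 2-(benzyloxy)-6-methoxybenzaldehyde
Product: 11 1-(benzyloxy)-2-(2,2-dibromoethenyl)-3-methoxybenzene
Conditions: CBr4, PPh3, CH2Cl2, 0 °C
Reagents that add atoms: carbon tetrabromide, BrC(Br)(Br)Br
Why: Corey–Fuchs dibromoolefination, a Wittig reaction of the ylide formed from CBr4 and PPh3, under neutral conditions that leave both ethers alone.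

Step 7
Reactants: 11 1-(benzyloxy)-2-(2,2-dibromoethenyl)-3-methoxybenzene
Product: 13 3-[2-(benzyloxy)-6-methoxyphenyl]prop-2-ynoic acid, via lithium arylacetylide 12 (not isolated)
Conditions: n-BuLi (2.2 equiv), THF, −78 °C; CO2, −78 °C to rt; aqueous HCl
Reagents that add atoms: carbon dioxide, O=C=O
Why: Second stage of the Corey–Fuchs sequence, in which butyllithium converts the dibromoalkene into the lithium acetylide (exchange, 1,2-shift, deprotonation) and CO2 carboxylates it.

Step 8
Reactants: 8 4-(benzyloxy)-3,5-dimethoxy-2-(trimethylsilyl)phenyl trifluoromethanesulfonate (1.5 equiv); 13 3-[2-(benzyloxy)-6-methoxyphenyl]prop-2-ynoic acid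
Product: 15 3-[2-(benzyloxy)-6-methoxyphenyl]-1-[3-(benzyloxy)-6-hydroxy-2,4-dimethoxyphenyl]prop-2-yn-1-one, via ring A aryne 14 (not isolated)
Conditions: CsF (4 equiv), anhydrous THF, sealed tube, 125 °C
Reagents that add atoms: none
Why: Fluoride attacks silicon in 8 and triflate leaves, giving aryne 14 whose strained bond joins the future C4a and C8a; the cesium carboxylate of 13 adds through oxygen at C8a, the C4a aryl anion attacks the neighbouring ester carbonyl through a four-membered transition state, and collapse of that adduct gives the o-acylphenoxide, a net insertion of the aryne into the acid C–O bond. The closest known reaction type is this same fluoride-induced insertion of arynes into carboxylic acid C–O bonds to give o-hydroxyaryl ketones, which has been applied to arylpropiolic acids. No ring is closed, so no closure mode applies, and no stereocentre is formed. The step needs regioselectivity, secured by the C5 methoxy flanking C4a: its inductive pull and the resulting aryne distortion send the nucleophile to the remote carbon C8a and place the negative charge at C4a, while C8 carries only hydrogen and exerts no opposing bias. It also needs acyl transfer to outrun protonation of the aryl anion, which anhydrous conditions, excess CsF and heat favour, and it needs the ynone to persist, which the chelated, weakly nucleophilic phenoxide and the hindered ring B terminus should allow.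

Step 9
Reactants: 15 3-[2-(benzyloxy)-6-methoxyphenyl]-1-[3-(benzyloxy)-6-hydroxy-2,4-dimethoxyphenyl]prop-2-yn-1-one
Product: 17 6-(benzyloxy)-2-[2-(benzyloxy)-6-methoxyphenyl]-5,7-dimethoxy-4H-chromen-4-one, via diethylamino enaminone 16 (not isolated)
Conditions: Et2NH (5 equiv), EtOH, rt then reflux
Reagents that add atoms: none
Why: Conjugate addition of diethylamine gives the enaminone, whose β-carbon (C2) is attacked by the C8a hydroxyl with loss of the amine, a known amine-mediated 6-endo cyclisation of o-hydroxyaryl ynones that shuts off the 5-exo aurone pathway; any 15 that closes in this sense already in step 8 is 17 itself, so the crude mixture can be used.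

Step 10
Reactants: 17 6-(benzyloxy)-2-[2-(benzyloxy)-6-methoxyphenyl]-5,7-dimethoxy-4H-chromen-4-one
Product: 18 6-(benzyloxy)-2-[2-(benzyloxy)-6-methoxyphenyl]-8-bromo-5,7-dimethoxy-4H-chromen-4-one
Conditions: NBS (1.05 equiv), DMF, 0 °C to rt, dark
Reagents that add atoms: N-bromosuccinimide, O=C1CCC(=O)N1Br
Why: Electrophilic aromatic substitution at C8, the only free ring A carbon, which is ortho to O1 and the C7 methoxy, para to the C5 methoxy and meta to the carbonyl-bearing C4a, so it should outcompete C3 and the ring B positions, as is usual for 5,7-dialkoxyflavones.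

Step 11
Reactants: 18 6-(benzyloxy)-2-[2-(benzyloxy)-6-methoxyphenyl]-8-bromo-5,7-dimethoxy-4H-chromen-4-one
Product: 19 6-(benzyloxy)-2-[2-(benzyloxy)-6-methoxyphenyl]-5,7,8-trimethoxy-4H-chromen-4-one
Conditions: NaOMe (excess), CuBr (0.3 equiv), DMF/MeOH, 110 °C
Reagents that add atoms: sodium methoxide, [Na+].[O-]C
Why: Copper-catalysed Ullmann-type methoxylation of the aryl bromide, a standard conversion of 8-bromoflavones into 8-methoxyflavones, to which the benzyl and methyl ethers are inert.

Step 12
Reactants: 19 6-(benzyloxy)-2-[2-(benzyloxy)-6-methoxyphenyl]-5,7,8-trimethoxy-4H-chromen-4-one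
Product: 20 6,2'-dihydroxy-5,7,8,6'-tetramethoxyflavone
Conditions: H2 (1 atm), 10% Pd/C, EtOAc/MeOH, rt
Reagents that add atoms: none
Why: Catalytic hydrogenolysis of both benzyl ethers over palladium on carbon at ambient pressure, conditions under which the chromone C2–C3 double bond and carbonyl are normally retained.

**Compound list**

1 | syringaldehyde (4-hydroxy-3,5-dimethoxybenzaldehyde) | COc1cc(C=O)cc(OC)c1O | starting material
2 | 4-(benzyloxy)-3,5-dimethoxybenzaldehyde | COc1cc(C=O)cc(OC)c1OCc1ccccc1 | intermediate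
3 | 4-(benzyloxy)-3,5-dimethoxyphenyl formate | COc1cc(OC=O)cc(OC)c1OCc1ccccc1 | intermediate
4 | 4-(benzyloxy)-3,5-dimethoxyphenol | COc1cc(O)cc(OC)c1OCc1ccccc1 | intermediate
5 | 4-(benzyloxy)-2-bromo-3,5-dimethoxyphenol | COc1cc(O)c(Br)c(OC)c1OCc1ccccc1 | intermediate
6 | [4-(benzyloxy)-2-bromo-3,5-dimethoxyphenoxy]trimethylsilane | COc1cc(O[Si](C)(C)C)c(Br)c(OC)c1OCc1ccccc1 | intermediate
7 | lithium 4-(benzyloxy)-3,5-dimethoxy-2-(trimethylsilyl)phenoxide | COc1cc([O-])c([Si](C)(C)C)c(OC)c1OCc1ccccc1.[Li+] | intermediate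
8 | 4-(benzyloxy)-3,5-dimethoxy-2-(trimethylsilyl)phenyl trifluoromethanesulfonate | COc1cc(OS(=O)(=O)C(F)(F)F)c([Si](C)(C)C)c(OC)c1OCc1ccccc1 | intermediate
9 | 2-hydroxy-6-methoxybenzaldehyde | COc1cccc(O)c1C=O | starting material
10 | 2-(benzyloxy)-6-methoxybenzaldehyde | COc1cccc(OCc2ccccc2)c1C=O | intermediate
11 | 1-(benzyloxy)-2-(2,2-dibromoethenyl)-3-methoxybenzene | COc1cccc(OCc2ccccc2)c1C=C(Br)Br | intermediate
12 | lithium [2-(benzyloxy)-6-methoxyphenyl]ethynide | COc1cccc(OCc2ccccc2)c1C#[C-].[Li+] | intermediate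
13 | 3-[2-(benzyloxy)-6-methoxyphenyl]prop-2-ynoic acid | OC(=O)C#Cc1c(OC)cccc1OCc1ccccc1 | intermediate
14 | 4-(benzyloxy)-3,5-dimethoxy-1,2-didehydrobenzene (ring A aryne, triple bond between the future C8a and C4a) | COC1=C(OCc2ccccc2)C(OC)=CC#C1 | intermediate
15 | 3-[2-(benzyloxy)-6-methoxyphenyl]-1-[3-(benzyloxy)-6-hydroxy-2,4-dimethoxyphenyl]prop-2-yn-1-one | COc1cc(O)c(C(=O)C#Cc2c(OC)cccc2OCc2ccccc2)c(OC)c1OCc1ccccc1 | intermediate
16 | (2E)-3-[2-(benzyloxy)-6-methoxyphenyl]-1-[3-(benzyloxy)-6-hydroxy-2,4-dimethoxyphenyl]-3-(diethylamino)prop-2-en-1-one (geometry assumed; either isomer can close) | COc1cc(O)c(C(=O)/C=C(/N(CC)CC)c2c(OC)cccc2OCc2ccccc2)c(OC)c1OCc1ccccc1 | intermediate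
17 | 6-(benzyloxy)-2-[2-(benzyloxy)-6-methoxyphenyl]-5,7-dimethoxy-4H-chromen-4-one | COc1cc2oc(-c3c(OC)cccc3OCc3ccccc3)cc(=O)c2c(OC)c1OCc1ccccc1 | intermediate
18 | 6-(benzyloxy)-2-[2-(benzyloxy)-6-methoxyphenyl]-8-bromo-5,7-dimethoxy-4H-chromen-4-one | COc1c(Br)c2oc(-c3c(OC)cccc3OCc3ccccc3)cc(=O)c2c(OC)c1OCc1ccccc1 | intermediate
19 | 6-(benzyloxy)-2-[2-(benzyloxy)-6-methoxyphenyl]-5,7,8-trimethoxy-4H-chromen-4-one | COc1c(OC)c2oc(-c3c(OC)cccc3OCc3ccccc3)cc(=O)c2c(OC)c1OCc1ccccc1 | intermediate
20 | 6,2'-dihydroxy-5,7,8,6'-tetramethoxyflavone (6-hydroxy-2-(2-hydroxy-6-methoxyphenyl)-5,7,8-trimethoxy-4H-chromen-4-one) | COc1cccc(O)c1-c1cc(=O)c2c(OC)c(O)c(OC)c(OC)c2o1 | target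

**Step count.** Total: 12 steps. Longest linear sequence: 9 steps (steps 1, 2, 3, 4, 8, 9, 10, 11, 12 from syringaldehyde).

**Steps most likely to fail**

Step 8. The C4a aryl anion may be protonated before the acyl shift, which would give plain O-arylation of the acid. The electron-rich propiolate may also lose CO2 at 125 °C, or the product phenoxide may react further with surplus aryne or close unselectively. The fallback sets out from bromophenol 5 and aldehyde 10 and comes back at flavone 17, so it replaces steps 6 to 9 by anionic acylation and oxidative chalcone cyclisation. Compound 5 is treated with n-BuLi (2.2 equiv, THF, −78 °C; O–H deprotonation, then bromine–lithium exchange) and the C-lithiated phenoxide is acylated with N-methoxy-N-methylacetamide to give 1-[3-(benzyloxy)-6-hydroxy-2,4-dimethoxyphenyl]ethan-1-one F1. Claisen–Schmidt condensation of the acetophenone with 10 (KOH, EtOH, rt) should give (2E)-3-[2-(benzyloxy)-6-methoxyphenyl]-1-[3-(benzyloxy)-6-hydroxy-2,4-dimethoxyphenyl]prop-2-en-1-one F2. Heating this chalcone with catalytic iodine in DMSO at 130 °C should close and dehydrogenate it to 17.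

Step 10. Bromination may stray to C3 of the pyranone or to C3'/C5' of the dialkoxyphenyl ring B, or go on to a dibromide. The fallback sets out from ynone 15 and comes back at bromoflavone 18. Bromine is introduced before ring closure, when ring A still has the free C8a hydroxyl ortho to C8 and no chromone C3 exists. NBS (1.0 equiv, CH2Cl2, −20 °C) should give 3-[2-(benzyloxy)-6-methoxyphenyl]-1-[3-(benzyloxy)-5-bromo-6-hydroxy-2,4-dimethoxyphenyl]prop-2-yn-1-one F3. The same diethylamine-mediated 6-endo closure as in step 9 (Et2NH, EtOH, rt then reflux) then gives 18.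

Step 11. At the hindered C8, flanked by O1 and the C7 methoxy, the copper cycle may lose bromine reductively, and hot methoxide may open the pyranone at C2. The fallback sets out from 18 and comes back at 19, and installs the oxygen through boron instead of copper. Miyaura borylation (bis(pinacolato)diboron, Pd(OAc)2, SPhos, KOAc, dioxane, 90 °C) should give 6-(benzyloxy)-2-[2-(benzyloxy)-6-methoxyphenyl]-5,7-dimethoxy-8-(4,4,5,5-tetramethyl-1,3,2-dioxaborolan-2-yl)-4H-chromen-4-one F4. Oxidation of the C–B bond (aqueous H2O2, NaHCO3, THF, 0 °C to rt) should give 6-(benzyloxy)-2-[2-(benzyloxy)-6-methoxyphenyl]-8-hydroxy-5,7-dimethoxy-4H-chromen-4-one F5. O-Methylation of this phenol (iodomethane, K2CO3, acetone, reflux) gives 19.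

**Further compounds**

F1 | step 8 | 1-[3-(benzyloxy)-6-hydroxy-2,4-dimethoxyphenyl]ethan-1-one | COc1cc(O)c(C(C)=O)c(OC)c1OCc1ccccc1
F2 | step 8 | (2E)-3-[2-(benzyloxy)-6-methoxyphenyl]-1-[3-(benzyloxy)-6-hydroxy-2,4-dimethoxyphenyl]prop-2-en-1-one | COc1cc(O)c(C(=O)/C=C/c2c(OC)cccc2OCc2ccccc2)c(OC)c1OCc1ccccc1
F3 | step 10 | 3-[2-(benzyloxy)-6-methoxyphenyl]-1-[3-(benzyloxy)-5-bromo-6-hydroxy-2,4-dimethoxyphenyl]prop-2-yn-1-one | COc1c(Br)c(O)c(C(=O)C#Cc2c(OC)cccc2OCc2ccccc2)c(OC)c1OCc1ccccc1
F4 | step 11 | 6-(benzyloxy)-2-[2-(benzyloxy)-6-methoxyphenyl]-5,7-dimethoxy-8-(4,4,5,5-tetramethyl-1,3,2-dioxaborolan-2-yl)-4H-chromen-4-one | COc1c(B2OC(C)(C)C(C)(C)O2)c2oc(-c3c(OC)cccc3OCc3ccccc3)cc(=O)c2c(OC)c1OCc1ccccc1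
F5 | step 11 | 6-(benzyloxy)-2-[2-(benzyloxy)-6-methoxyphenyl]-8-hydroxy-5,7-dimethoxy-4H-chromen-4-one | COc1c(O)c2oc(-c3c(OC)cccc3OCc3ccccc3)cc(=O)c2c(OC)c1OCc1ccccc1
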